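A ratio opens the books: 1.50 equiv of reagent to substrate in winter, the flask where everything goes in together at the start, so substrate is the limiting reagent and 0.500 equiv of reagent has no substrate to meet. Each mole of target costs one mole of reagent and each mole of over-reaction product costs two, for it has passed through target, so we need the price of the second entry against the first.

the same everywhere: catalyst 0.31 mol%
- Friday's: substrate 0.011 M; reagent 1.5 equiv; temperature −15 °C; run made earlier
- Thursday's: substrate 0.011 M; reagent 0.75 equiv; temperature 0 °C; run made earlier
- Monday's: substrate 0.011 M; reagent 3 equiv; temperature −15 °C; run made earlier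
- Wednesday's: substrate 0.0055 M; reagent 1.5 equiv; temperature 0 °C; run made earlier
- dawn: substrate 0.011 M (fed, over 1.5 h); reagent 1.50 equiv; the addition at −30 °C, then warmed to 0 °C; the feed brings no volume worth counting; time 2.0 h
- noon: substrate 0.011 M; reagent 1.50 equiv (fed, over 1.5 h); temperature 0 °C; all else is in the flask from the start; the feed brings no volume worth counting; time 2.0 h
- autumn: substrate 0.011 M (fed, over 1.5 h); reagent 1.50 equiv; temperature 0 °C; all else is in the flask from the start; the feed brings no volume worth counting; time 2.0 h
- winter: substrate 0.011 M; reagent 1.50 equiv; temperature 0 °C; everything together at the start; time 2.0 h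

Friday's run (percent of the substrate charged)

| time / h | target / % | over-reaction product / % |
|---|---|---|
| 0.333 | 68.6 | 3.6 |
| 0.667 | 82.1 | 4.8 |
| 1.00 | 89.7 | 6.4 |
| 1.33 | 87.0 | 7.8 |
| 2.00 | 87.9 | 9.9 |
| 3.00 | 84.3 | 15.7 |

Thursday's run (percent of the substrate charged)

| time / min | target / % | over-reaction product / % |
|---|---|---|
| 6.00 | 33.2 | 0 |
| 8.00 | 38.1 | 0.6 |
| 12.0 | 45.0 | 0.6 |
| 20.0 | 52.8 | 2.8 |
| 30.0 | 58.2 | 2.1 |
| 50.0 | 65.2 | 1.3 |
| 80.0 | 66.0 | 1.3 |

Monday's run (percent of the substrate charged)

| time / h | target / % | over-reaction product / % |
|---|---|---|
| 0.200 | 80.4 | 5.1 |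
| 0.250 | 85.5 | 4.0 |
| 0.417 | 88.4 | 8.0 |
| 0.667 | 85.3 | 12.2 |
| 1.00 | 80.9 | 18.5 |
| 2.00 | 65.4 | 34.2 |
| 3.00 | 55.2 | 45.5 |

Wednesday's run (percent of the substrate charged)

| time / min | target / % | over-reaction product / % |
|---|---|---|
| 15.0 | 39.0 | 1.2 |
| 30.0 | 55.8 | 4.0 |
| 40.0 | 61.7 | 6.4 |
| 60.0 | 70.2 | 10.2 |
| 80.0 | 74.5 | 10.6 |

(readings scatter by 1 percentage point)



1. the best flask by share of target in target plus over-reaction product; "all alike" if 1.5 percentage points covers them all (dawn / noon / autumn / winter / all alike)
2. share of target in target plus over-reaction product at the end, dawn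
3. share of target in target plus over-reaction product at the end, noon
4. share of target in target plus over-reaction product at the end, autumn
5. share of target in target plus over-reaction product at the end, winter

We take the second entry from Wednesday's run at 0 °C, assuming that the rate is κ·c(reagent)·c(target) and needs no catalyst. Between 15.0 min and 80.0 min over-reaction product rose 9.4 percentage points, with target near 56.8% and c(reagent) near 0.00448 M. So the wear constant κ, the fraction of target lost per hour and per molar of reagent, reads 34.1 /M/h, with the scatter of those readings.

Thursday's run has winter's c(substrate) and catalyst loading, and its first reading gives the main step 628 /M/h, so the selectivity factor σ is 18.4. For two steps in series sharing one reagent, target peaks at the reciprocal of σ raised to the power one over σ less one, here 84.6%, and at that moment substrate stands at target over σ, 4.60%, and over-reaction product at the remainder, 10.8%, which leaves 0.438 equiv of reagent. We give the main step the first half of the time, 1.00 h, and substrate's lifetime is 0.0965 h on the charged reagent and 0.331 h at the peak, both shorter than that span. In the second 1.00 h we book the 4.60% of substrate as target and then the wear: holding reagent at the peak's level, which overcounts, costs 14 points of target. Our books close at 75.3% target in winter, with 0.252 equiv of reagent unspent.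

The forecast names dawn best, with 89% for dawn, 86% for noon, 78% for autumn, where “it is worst”, and 82% for winter; our winter figure stands below it.

Winter gives 74.3%, and dawn leads with 88.7%, ahead of noon at 83.7% and autumn at 75.9%.

    reagent + target → over-reaction product (k = 0.620 /M/min, Ea = 47.0 kJ/mol)
    substrate + reagent + catalyst → catalyst + target (k = 2.90 × 10⁵ /M²/min, Ea = 23.0 kJ/mol)
    (constants at 0 °C)

Between 1.00 h and 2.00 h winter's over-reaction product went from 16.2% to 25.6%, while reagent fell from 24.0% to 16.4% of its charge. κ on the mean reagent and target of that span gives 8.9 points. In dawn, read on at 3.0 h, the same κ on the means since 2.00 h gives 11 points, and over-reaction product went from 10.7% to 22.3%.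

The earlier runs and the new flask are calculated for substances that don't exist; scatter was added.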